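**Retrosynthetic overview**

1. Side chain locants run from C1' (OCH2) to C8' (=CH2). The target is cut at C4'–C3' into an E-alkenyl triflate that already carries the coumarin (C1'–C3') and an erythro epoxy alcohol (C4'–C8'); a nickel-catalysed reductive epoxide–alkenyl cross-electrophile coupling joins them in the last step, without protecting groups.
2. Enabling feature: the C5' hydroxyl sits on the carbon next to C4' and is homoallylic to C2'=C3', so C4', C5' and the C5' oxygen are the three ring atoms of a terminal oxirane opened at C4'; the 5',6'-anti-diol corresponds to the erythro oxiranyl carbinol.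
3. Alkenyl triflate half: Mitsunobu O-alkylation of 7-hydroxy-8-methoxycoumarin with (E)-4-hydroxybut-2-en-2-yl triflate, made from ethyl acetoacetate by E-selective enol triflation and ester reduction.
4. Epoxy alcohol half: methyl (S)-glycidate supplies C5'; Weinreb amide, isopropenyl ketone, then chelation-controlled reduction sets C6'.
5. Rings: none is formed; the benzopyranone is bought intact and the oxirane of the glycidate is carried through and opened in the key step.

Key step: step 7

Assumption: 7-hydroxy-8-methoxycoumarin, methyl (S)-glycidate and isopropenylmagnesium bromide solution are taken as purchasable.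

**Route**

Step 1
Reactants: 1 ethyl acetoacetate
Product: 2 ethyl (2E)-3-{[(trifluoromethyl)sulfonyl]oxy}but-2-enoate
Conditions: Tf2O, aq Me4NOH, toluene, 5 °C
Reagents that add atoms: trifluoromethanesulfonic anhydride, O=S(=O)(OS(=O)(=O)C(F)(F)F)C(F)(F)F
Why: Schotten–Baumann-type O-sulfonylation of the β-keto ester enolate, in which the non-coordinating tetramethylammonium counter-ion lets the enolate react from its open, non-chelated form so that the triflate should end up trans to the ester (E), whereas a chelating lithium base would give the Z isomer.

Step 2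
Reactants: 2 ethyl (2E)-3-{[(trifluoromethyl)sulfonyl]oxy}but-2-enoate
Product: 4 (2E)-4-hydroxybut-2-en-2-yl trifluoromethanesulfonate, via enal triflate 3 (not isolated)
Conditions: i-Bu2AlH (2.3 equiv), CH2Cl2, −78 to −40 °C; aq potassium sodium tartrate
Reagents that add atoms: none
Why: 1,2-reduction of the conjugated ester by two hydride transfers from i-Bu2AlH through aldehyde 3, the electrophilic aluminium hydride leaving the enol triflate and the double bond untouched at low temperature so that the E geometry is kept.

Step 3
Reactants: 4 (2E)-4-hydroxybut-2-en-2-yl trifluoromethanesulfonate; 5 7-hydroxy-8-methoxy-2H-chromen-2-one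
Product: 6 (2E)-4-[(8-methoxy-2-oxo-2H-chromen-7-yl)oxy]but-2-en-2-yl trifluoromethanesulfonate
Conditions: PPh3, DIAD, THF, 0 °C to rt
Reagents that add atoms: none
Why: Mitsunobu etherification in which the acidic 7-hydroxyl of the coumarin displaces the phosphonium-activated primary allylic oxygen at C1' by SN2, so no stereocentre is involved and the E-enol triflate is carried through unchanged.

Step 4
Reactants: 7 methyl (2S)-oxirane-2-carboxylate
Product: 8 (2S)-N-methoxy-N-methyloxirane-2-carboxamide
Conditions: MeNH(OMe)·HCl, i-PrMgCl, THF, −20 °C
Reagents that add atoms: N,O-dimethylhydroxylamine hydrochloride, CNOC.Cl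
Why: Weinreb amide synthesis by ester-to-amide exchange with the chloromagnesium amide formed in situ, which at −20 °C should outpace any attack on the oxirane and leaves its stereocentre untouched.

Step 5
Reactants: 8 (2S)-N-methoxy-N-methyloxirane-2-carboxamide; 9 isopropenylmagnesium bromide
Product: 10 2-methyl-1-[(2S)-oxiran-2-yl]prop-2-en-1-one
Conditions: THF, −78 to −20 °C; inverse quench into cold aq NaHSO4/Et2O; used at once in solution
Reagents that add atoms: none
Why: Weinreb ketone synthesis, in which the alkenyl Grignard reagent adds once and the five-membered magnesium chelate of the tetrahedral adduct survives until the cold acidic quench, which also protonates the released amine before it can add to the vinyl ketone, while the oxirane carbon is not enolised and keeps its S configuration.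

Step 6
Reactants: 10 2-methyl-1-[(2S)-oxiran-2-yl]prop-2-en-1-one
Product: 11 (1R)-2-methyl-1-[(2S)-oxiran-2-yl]prop-2-en-1-ol
Conditions: Zn(BH4)2, Et2O, −30 °C; aq NH4Cl
Reagents that add atoms: none
Why: chelation-controlled 1,2-reduction of an α,β-epoxy ketone, in which zinc bridges the ketone oxygen and the oxirane oxygen and hydride attacks the carbonyl face remote from the oxirane CH2 group, so the new C6' carbinol should be R (erythro to the oxirane C–O bond) while the mild borohydride spares the oxirane and the enone β-carbon.

Step 7
Reactants: 6 (2E)-4-[(8-methoxy-2-oxo-2H-chromen-7-yl)oxy]but-2-en-2-yl trifluoromethanesulfonate; 11 (1R)-2-methyl-1-[(2S)-oxiran-2-yl]prop-2-en-1-ol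
Product: 13 7-{[(2E,5S,6R)-5,6-dihydroxy-3,7-dimethylocta-2,7-dien-1-yl]oxy}-8-methoxy-2H-chromen-2-one (target), via iodohydrin 12 (not isolated)
Conditions: NiCl2(dme) (10 mol%), 2,2'-bipyridine (10 mol%), NaI (25 mol%), Et3N·HCl (1 equiv), Mn powder (2 equiv), DMPU, rt; 11 in 1.5-fold excess
Reagents that add atoms: sodium iodide, [Na+].[I-] (iodine enters intermediate 12 only and leaves again; none of it stays in 13)
Why: Et3N·HCl with catalytic NaI opens the terminal oxirane of 11 by SN2 attack of iodide at C4' to give iodohydrin 12, bipyridine-ligated zerovalent nickel inserts into the C3'–O bond of the enol triflate with retention of the E geometry, the alkenylnickel species captures the primary C4' radical generated from 12 by iodine abstraction, and reductive elimination from trivalent nickel forms the C4'–C3' bond while Mn returns nickel to its low-valent state. The closest known reaction type is the nickel-catalysed, iodide-co-catalysed reductive cross-electrophile coupling of terminal epoxides with aryl or alkenyl halides and triflates, which gives the alcohol from attack at the less hindered oxirane carbon. No ring is closed (the oxirane is opened) and no stereocentre is created: the C5'–O bond is never broken and C6' is a spectator, so the (5'S,6'R)-anti-diol is delivered from 11 unchanged, and the alkene stays E because both events at C3' are stereoretentive. The step needs regioselectivity for C4' over C5', which the unhindered CH2 terminus of the monosubstituted oxirane secures, and cross- over homo-coupling, which the different activation modes of the two carbons secure (two-electron oxidative addition at the sp2 triflate, radical formation at the sp3 iodide). It also needs chemoselectivity towards the coumarin lactone, the allylic aryl ether, the isopropenyl group and two free hydroxyls, which the neutral, proton-buffered, room-temperature conditions should respect. In this one operation the two halves are joined, the C5' carbinol is unveiled and the unprotected target is released.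

**Compound list**

1 | ethyl acetoacetate (ethyl 3-oxobutanoate) | CCOC(=O)CC(C)=O | starting material
2 | ethyl (2E)-3-{[(trifluoromethyl)sulfonyl]oxy}but-2-enoate | CCOC(=O)/C=C(\C)OS(=O)(=O)C(F)(F)F | intermediate
3 | (2E)-4-oxobut-2-en-2-yl trifluoromethanesulfonate | O=C/C=C(\C)OS(=O)(=O)C(F)(F)F | intermediate
4 | (2E)-4-hydroxybut-2-en-2-yl trifluoromethanesulfonate | OC/C=C(\C)OS(=O)(=O)C(F)(F)F | intermediate
5 | 7-hydroxy-8-methoxy-2H-chromen-2-one | COc1c(O)ccc2ccc(=O)oc12 | starting material
6 | (2E)-4-[(8-methoxy-2-oxo-2H-chromen-7-yl)oxy]but-2-en-2-yl trifluoromethanesulfonate | COc1c(OC/C=C(\C)OS(=O)(=O)C(F)(F)F)ccc2ccc(=O)oc12 | intermediate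
7 | methyl (2S)-oxirane-2-carboxylate | COC(=O)[C@@H]1CO1 | starting material
8 | (2S)-N-methoxy-N-methyloxirane-2-carboxamide | CON(C)C(=O)[C@@H]1CO1 | intermediate
9 | isopropenylmagnesium bromide (prop-1-en-2-ylmagnesium bromide) | C=C(C)[Mg]Br | starting material
10 | 2-methyl-1-[(2S)-oxiran-2-yl]prop-2-en-1-one | C=C(C)C(=O)[C@@H]1CO1 | intermediate
11 | (1R)-2-methyl-1-[(2S)-oxiran-2-yl]prop-2-en-1-ol | C=C(C)[C@@H](O)[C@@H]1CO1 | intermediate
12 | (2R,3R)-1-iodo-4-methylpent-4-ene-2,3-diol | C=C(C)[C@@H](O)[C@@H](O)CI | intermediate
13 | 7-{[(2E,5S,6R)-5,6-dihydroxy-3,7-dimethylocta-2,7-dien-1-yl]oxy}-8-methoxy-2H-chromen-2-one | C=C(C)[C@@H](O)[C@@H](O)C/C(C)=C/COc1ccc2ccc(=O)oc2c1OC | target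

**Step count**

Total steps: 7. Longest linear sequence: 4 steps (steps 4, 5, 6 and 7 from methyl (2S)-oxirane-2-carboxylate; steps 1, 2, 3 and 7 from ethyl acetoacetate are equally long).

**Steps most likely to fail**

Step 7. The alkenyl triflate may be lost by homocoupling or protodetriflation, low-valent nickel may ionise the allylic aryl ether, or the C4' radical may be intercepted by the coumarin C3=C4 bond before it reaches nickel. The fallback makes the same C4'–C3' bond by a two-electron epoxide opening and builds the alkene afterwards; it sets out from 11 and comes back to the route at 13.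
- 11 is silylated (TBSCl, imidazole, DMF) to tert-butyl(dimethyl){[(1R)-2-methyl-1-[(2S)-oxiran-2-yl]prop-2-en-1-yl]oxy}silane F1.
- The oxirane of F1 is opened at C4' by lithium (trimethylsilyl)acetylide with BF3·OEt2 in THF at −78 °C to give (3R,4S)-3-{[tert-butyl(dimethyl)silyl]oxy}-2-methyl-7-(trimethylsilyl)hept-1-en-6-yn-4-ol F2.
- Tetrabutylammonium fluoride in THF removes both silyl groups to give (3R,4S)-2-methylhept-1-en-6-yne-3,4-diol F3.
- Carboalumination of the terminal alkyne (Me3Al in excess, Cp2ZrCl2, CH2Cl2) adds methyl and aluminium syn; the alkenylalane is converted to its ate complex with n-BuLi and trapped with paraformaldehyde to give (2E,5S,6R)-3,7-dimethylocta-2,7-diene-1,5,6-triol F4.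
- A Mitsunobu reaction of the primary allylic hydroxyl of F4, the most reactive of the three, with 5 (PPh3, DIAD, THF, 0 °C) should give 13.

Step 5. The released N,O-dimethylhydroxylamine or a second equivalent of 9 may add in conjugate fashion to the vinyl ketone, magnesium halide may open the oxirane, and the ketone may polymerise on concentration. The fallback replaces acyl substitution by aldehyde addition and oxidation, so no nucleophilic amine is ever present; it sets out from 7 and comes back to the route at 10.
- 7 is reduced with i-Bu2AlH (1.05 equiv, CH2Cl2, −78 °C) to (2S)-oxirane-2-carbaldehyde F5, held in the flask as its aluminium hemiacetal.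
- 9 is added at −78 °C and the mixture warmed to 0 °C to give 2-methyl-1-[(2S)-oxiran-2-yl]prop-2-en-1-ol (mixture of carbinol epimers) F6.
- Allylic oxidation of F6 with MnO2 (CH2Cl2, rt) gives 10 in solution for step 6.

Step 6. Incomplete chelation may give poor facial selectivity, and hydride may add to the enone β-carbon. The fallback fixes C6' by SN2 inversion and not by the facial preference of a hydride; it sets out from 10 and comes back to the route at 11.
- 10 is reduced under conditions that suppress conjugate reduction (NaBH4, CeCl3·7H2O, MeOH, −78 °C) and the epimers are separated.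
- The threo epimer (1S)-2-methyl-1-[(2S)-oxiran-2-yl]prop-2-en-1-ol F7 is esterified with inversion in a Mitsunobu reaction (4-nitrobenzoic acid, PPh3, DIAD, toluene, 0 °C) to (1R)-2-methyl-1-[(2S)-oxiran-2-yl]prop-2-en-1-yl 4-nitrobenzoate F8.
- Brief methanolysis of F8 (K2CO3, MeOH, 0 °C, short contact to avoid Payne rearrangement) gives 11.

**Further compounds**

F1 | step 7 | tert-butyl(dimethyl){[(1R)-2-methyl-1-[(2S)-oxiran-2-yl]prop-2-en-1-yl]oxy}silane | C=C(C)[C@@H](O[Si](C)(C)C(C)(C)C)[C@@H]1CO1
F2 | step 7 | (3R,4S)-3-{[tert-butyl(dimethyl)silyl]oxy}-2-methyl-7-(trimethylsilyl)hept-1-en-6-yn-4-ol | C=C(C)[C@@H](O[Si](C)(C)C(C)(C)C)[C@@H](O)CC#C[Si](C)(C)C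
F3 | step 7 | (3R,4S)-2-methylhept-1-en-6-yne-3,4-diol | C=C(C)[C@@H](O)[C@@H](O)CC#C
F4 | step 7 | (2E,5S,6R)-3,7-dimethylocta-2,7-diene-1,5,6-triol | C=C(C)[C@@H](O)[C@@H](O)C/C(C)=C/CO
F5 | step 5 | (2S)-oxirane-2-carbaldehyde | O=C[C@@H]1CO1
F6 | step 5 | 2-methyl-1-[(2S)-oxiran-2-yl]prop-2-en-1-ol (mixture of carbinol epimers) | C=C(C)C(O)[C@@H]1CO1
F7 | step 6 | (1S)-2-methyl-1-[(2S)-oxiran-2-yl]prop-2-en-1-ol | C=C(C)[C@H](O)[C@@H]1CO1
F8 | step 6 | (1R)-2-methyl-1-[(2S)-oxiran-2-yl]prop-2-en-1-yl 4-nitrobenzoate | C=C(C)[C@@H](OC(=O)c1ccc(cc1)[N+](=O)[O-])[C@@H]1CO1
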